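## Analysis of the target

Laxiflorin (19) is a flavanone: ring A (benzo) is fused to the dihydropyranone ring C, and C2 carries the 4-hydroxy-3-methoxyphenyl ring B. Ring A is fully substituted. O1 (on C8a), the 5-OH and the 7-OH form a phloroglucinol pattern, C6 carries a 2-hydroxyethyl chain and C8 a prenyl group, so C6 and C8 differ only in which neighbouring oxygen is O1. The single stereocentre is C2 (S). It is benzylic, bonded to O1 and β to the C4 ketone, has no second stereocentre to relay from, and with free 4'-OH and 5-OH it is lost under base by retro-oxa-Michael opening to the chalcone. The sensitive groups are the prenyl alkene next to the 7-oxygen (acid closes it to a chroman; hydrogenation and electrophilic oxidants attack it), three phenols and a primary alcohol. The difficulty lies in the regiochemistry of the hexasubstituted ring A and in forming C2 enantioselectively under conditions that never open ring C. The strategy reads O1, C8a, C4a and C4 as a 1-oxadiene, an ortho-quinone methide latent in a ring A salicylaldehyde whose formyl carbon is C4, and C2–C3 with ring B as a protected 2-methoxy-4-vinylphenol. An oxa-[4+2] cycloaddition then forms O1–C2 and C3–C4 in one step.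

## Retrosynthetic reasoning

**19 to 18.** Only protecting groups are removed: three methoxymethyl ethers (O5, O7, O4') and the silyl ether of the chain. All are acid-labile, so one operation clears them. They stay to the end because free phenols would interfere with the oxidation at C4 and, as phenoxides, would open ring C.

**18 to 16.** The C4 carbonyl is traced back to a C4 methyl ether. The cycloaddition delivers C4 at the aldehyde oxidation level with one methoxy group, and hydride abstraction from this doubly activated C–H gives the ketone through hemiketal 17. The C4 configuration of 16 is therefore of no consequence.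

**16 to 11 and 13.** O1–C2 and C3–C4 are cut together. This divides ring C into two stable, achiral pieces of similar size. C3–C4 joins the nucleophilic terminal carbon of 13 to the electrophilic carbon of the oxadiene, and O1–C2 forms at the carbon that best carries positive charge, so the orientation is fixed by polarity. A cut at C2–C3 or at O1–C2 alone would need an acetophenone-type ring A and an aldol/oxa-Michael sequence that sets C2 under basic, reversible conditions. In the forward direction 11 passes through acetal 14 to quinone methide 15, and a chiral acid has to choose the face on which C2 is formed. This demands that 11 has exactly one free phenol, flanked by the prenyl and formyl groups.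

**11 to 10, then to 8 and 9.** The formyl bond (C4–C4a) and the prenyl bond at C8 are both cut ortho to the free phenol. In 8 the only two unsubstituted ring positions are equivalent and both ortho to the hydroxyl, so each substitution has one possible site. The oxygen that becomes O1 is thereby fixed as the one para to the chain. Prenylation comes first because the phenoxide of 8 is a better carbon nucleophile than a chelated salicylaldehyde.

**8 to 7, 6, 4 and 3.** The hydroxyethyl chain is traced through borane 5 and alkene 4 to a formyl group. The benzyl ether on the para oxygen keeps that oxygen distinct from the two acetal-protected ones, and it is removed by hydrogenolysis before any alkene is in the molecule.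

**3 to 2 to 1.** The formyl group of 1 differentiates the three oxygens. The hydroxyl para to it is the most acidic and the only one not chelated, so it takes the benzyl group. The two chelated hydroxyls then take the methoxymethyl groups. The formyl carbon thus steers the protection and ends as the benzylic carbon of the chain.

**13 to 12.** The phenol of 12 is masked as a methoxymethyl ether, which keeps the styrene electron-rich and falls in the final acid step with the other acetals.

## Alternatives that were turned down

**Alternative 1:** Ring A is disconnected at C4a–C5 and built last from the open-chain precursor A1. A1 is a (2S)-2-aryl-2,3-dihydropyran-4-one whose C8a carries a prenylated β-keto chain ending in a γ-butyrolactone. In the forward step base forms the extended enolate, C4a attacks the lactone carbonyl C5, the expelled alkoxide becomes the hydroxyethyl chain, and enolisation aromatises ring A to A2.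
- In favour: all ring A substituents come from the chain, so there is no aromatic regiochemistry problem and ring A needs no protecting groups.
- Stronger than the chosen route on one point: C2 would come from an established catalytic asymmetric hetero-Diels–Alder construction of the dihydropyranone.
- Against: A1 has several acidic sites, and the most acidic one (C6–H, between lactone and ketone) gives an unproductive enolate. The needed nucleophile is the vinylogous carbon C4a. O-acylation, retro-Claisen cleavage and base-induced β-elimination of O1 (which scrambles C2) all compete. Assembling A1 needs several C–C bond formations on a sensitive chain.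
- In its place the chosen route keeps ring A aromatic from a commercial aldehyde and creates C2 under acid in the step that closes ring C, at the cost of more protecting groups.

**Alternative 2:** Ring C is disconnected at C2–C3. The precursor is diazoketone A3, a ring A aryl diazomethyl ketone whose ortho oxygen O1 carries the ring B benzyl group. A chiral dirhodium tetracarboxylate, Rh2(O2CR*)4, would generate the carbenoid at C3, which inserts into the benzylic C2–H bond to give A4.
- Stronger than the chosen route on two points: the ketone is delivered directly, and enantioselective carbenoid insertion next to an ether oxygen is an established reaction type.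
- Against: attack of the carbenoid on the lone pair of O1 gives a five-membered oxonium ylide, and a benzyl shift then leads to a benzofuranone. The prenyl alkene and the electron-rich arenes invite cyclopropanation and aromatic addition. A3 must be made by acylating a diazoalkane with a doubly ortho-substituted, hindered acid derivative. Ring A still needs the same oxygen differentiation, and four silyl groups are carried.
- In its place the chosen route forms both ring C bonds between two fragments, needs no diazo compound and uses the aldehyde rather than the hindered acid, and pays with one oxidation at C4.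

**Alternative 3:** Ring A is disconnected at C8–C8a and C4a–C5. The bis-silyloxy diene A5 (carbons C5 to C8, from an acyl butyrolactone) would add across the C4a=C8a bond of the (S)-bromodihydropyranone A6. Collapse of the lactone ketal, dehydrobromination and enolisation then give A7.
- As strong or stronger: it is equally convergent, it builds the whole of ring A with regiochemistry set by the polarisation of both partners, and it ends with ring A unprotected, so the endgame is shorter.
- Against: the dienophile is a vinylogous ester deactivated by O1. The diene is substituted at both termini and at C6, and its C7=C8 geometry must be controlled. Heat or strong Lewis acid would be needed, which endangers the silyl ketene acetal and the C2–O1 bond of A6.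
- In its place the chosen route forms its bonds at low temperature with polarity-matched partners and takes ring A from simple aromatic chemistry.

Key step: step 10

Remark on the chemistry: the acid enantiomer for step 10 is the one that leaves open the C4 face whose endo transition state gives 2S. The sense of induction cannot be derived from structure alone, and that enantiomer would be assigned by a test reaction.

## Route

Step 1
Reactants: 1 2,4,6-trihydroxybenzaldehyde
Product: 2 4-(benzyloxy)-2,6-dihydroxybenzaldehyde
Conditions: BnBr (1.0 equiv), NaHCO3, DMF, 40 °C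
Reagents that add atoms: benzyl bromide, BrCc1ccccc1
Why: Williamson etherification; the 4-OH is the most acidic hydroxyl (para to the formyl group) and the only one not hydrogen-bonded to the carbonyl, so one equivalent of halide with a weak base should alkylate it first.

Step 2
Reactants: 2 4-(benzyloxy)-2,6-dihydroxybenzaldehyde
Product: 3 4-(benzyloxy)-2,6-bis(methoxymethoxy)benzaldehyde
Conditions: NaH, MOMCl, DMF, 0 °C to rt
Reagents that add atoms: chloromethyl methyl ether, COCCl
Why: Double O-alkylation of the two chelated phenols as sodium phenoxides with the hard chloromethyl ether; the aldehyde has no enolisable position and the benzyl ether is inert.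

Step 3
Reactants: 3 4-(benzyloxy)-2,6-bis(methoxymethoxy)benzaldehyde
Product: 4 5-(benzyloxy)-2-ethenyl-1,3-bis(methoxymethoxy)benzene
Conditions: Ph3PCH3Br, KOtBu, THF, 0 °C to rt
Reagents that add atoms: methyltriphenylphosphonium bromide, C[P+](c1ccccc1)(c1ccccc1)c1ccccc1.[Br-]
Why: Wittig methylenation with the non-stabilised ylide should convert the hindered, electron-rich aldehyde to the styrene; acetal and benzyl ethers are stable to the ylide.

Step 4
Reactants: 4 5-(benzyloxy)-2-ethenyl-1,3-bis(methoxymethoxy)benzene
Product: 6 2-[4-(benzyloxy)-2,6-bis(methoxymethoxy)phenyl]ethan-1-ol, via alkylborane 5 (not isolated)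
Conditions: 9-BBN, THF, 0 °C to rt; then NaOH, H2O2, 0 °C
Reagents that add atoms: hydrogen peroxide, OO (the hydroxyl oxygen); 9-borabicyclo[3.3.1]nonane, B1C2CCCC1CCC2 (its atoms are present only in 5)
Why: Brown hydroboration–oxidation; the bulky dialkylborane places boron on the terminal carbon of the styrene, and alkaline peroxide oxidises the C–B bond of 5 with retention to give the primary alcohol.

Step 5
Reactants: 6 2-[4-(benzyloxy)-2,6-bis(methoxymethoxy)phenyl]ethan-1-ol
Product: 7 {2-[4-(benzyloxy)-2,6-bis(methoxymethoxy)phenyl]ethoxy}(tert-butyl)dimethylsilane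
Conditions: TBSCl, imidazole, DMF, rt
Reagents that add atoms: tert-butyldimethylsilyl chloride, CC(C)(C)[Si](C)(C)Cl
Why: Standard silylation of a primary alcohol; it keeps the chain oxygen out of the alkylation in step 7 and out of acetal exchange in step 10.

Step 6
Reactants: 7 {2-[4-(benzyloxy)-2,6-bis(methoxymethoxy)phenyl]ethoxy}(tert-butyl)dimethylsilane
Product: 8 4-[2-(tert-butyldimethylsilyloxy)ethyl]-3,5-bis(methoxymethoxy)phenol
Conditions: H2 (1 atm), Pd/C (10%), EtOAc, rt
Reagents that add atoms: none
Why: Hydrogenolysis of the benzyl aryl ether frees the phenol para to the chain; ethyl acetate as solvent spares the silyl ether and the acetals, and no alkene is yet present.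

Step 7
Reactants: 8 4-[2-(tert-butyldimethylsilyloxy)ethyl]-3,5-bis(methoxymethoxy)phenol; 9 prenyl bromide
Product: 10 4-[2-(tert-butyldimethylsilyloxy)ethyl]-3,5-bis(methoxymethoxy)-2-(3-methylbut-2-en-1-yl)phenol
Conditions: NaH, toluene, 0 °C; then 9 (1.0 equiv), rt
Reagents that add atoms: none
Why: ortho-C-Alkylation of a sodium phenoxide in a non-polar solvent; the tight ion pair directs the allylic bromide to the ring carbon next to oxygen by SN2 without allylic transposition, and with the para position blocked and both ortho positions equivalent only one C-prenyl isomer can form.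

Step 8
Reactants: 10 4-[2-(tert-butyldimethylsilyloxy)ethyl]-3,5-bis(methoxymethoxy)-2-(3-methylbut-2-en-1-yl)phenol
Product: 11 5-[2-(tert-butyldimethylsilyloxy)ethyl]-2-hydroxy-4,6-bis(methoxymethoxy)-3-(3-methylbut-2-en-1-yl)benzaldehyde
Conditions: MgCl2, Et3N, (CH2O)n, MeCN, reflux
Reagents that add atoms: paraformaldehyde (as formaldehyde), C=O
Why: Casiraghi–Skattebøl ortho-formylation; the magnesium phenoxide delivers formaldehyde to the only free ring position and a second formaldehyde oxidises the benzylic alkoxide by hydride transfer, which should leave the prenyl group and the acetals untouched.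

Step 9
Reactants: 12 2-methoxy-4-vinylphenol
Product: 13 4-ethenyl-2-methoxy-1-(methoxymethoxy)benzene
Conditions: MOMCl, i-Pr2NEt, CH2Cl2, 0 °C to rt
Reagents that add atoms: chloromethyl methyl ether, COCCl
Why: O-Alkylation of the phenol; the para-alkoxy group keeps the styrene nucleophilic and the acetal is cleaved in the final acid step with the others.

Step 10
Reactants: 11 5-[2-(tert-butyldimethylsilyloxy)ethyl]-2-hydroxy-4,6-bis(methoxymethoxy)-3-(3-methylbut-2-en-1-yl)benzaldehyde; 13 4-ethenyl-2-methoxy-1-(methoxymethoxy)benzene
Product: 16 (2S,4S)-6-[2-(tert-butyldimethylsilyloxy)ethyl]-4-methoxy-2-[3-methoxy-4-(methoxymethoxy)phenyl]-5,7-bis(methoxymethoxy)-8-(3-methylbut-2-en-1-yl)chromane (2,4-cis), via dimethyl acetal 14 (not isolated), via methoxy ortho-quinone methide 15 (not isolated)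
Conditions: 3,3'-bis(2,4,6-triisopropylphenyl)-1,1'-binaphthyl-2,2'-diyl hydrogen phosphate (10 mol%, enantiomer chosen for the 2S configuration of 16), HC(OMe)3 (2 equiv), 13 (2.5 equiv), 5 Å MS, toluene, −20 °C to rt
Reagents that add atoms: trimethyl orthoformate, COC(OC)OC
Why: Proposed new method: the acid and the orthoformate convert 11 into acetal 14, which loses methanol to an O-methyl oxocarbenium ion paired with the chiral phosphate; this is the protonated form of quinone methide 15, in which O1, C8a, C4a and C4 make up a 1-oxadiene. The terminal carbon of 13 attacks C4, and the benzylic cation developing at C2, stabilised by the para oxygen of ring B, is captured by O1, an inverse-demand oxa-[4+2] that is strongly asynchronous or stepwise. The closest known reaction types are the acid-promoted cycloaddition of salicylaldehyde acetals with styrenes to racemic 2-aryl-4-alkoxychromans and chiral phosphoric acid catalysed cycloadditions of ortho-quinone methides with alkenes; the enantioselective intermolecular union of an alkoxy quinone methide with a styrene that has no hydrogen-bond donor has not been shown. Ring C is closed by the cycloaddition itself, and in the stepwise limit the last bond O1–C2 forms by 6-exo-trig capture of the quinoid benzylic cation. C2 is set by the catalyst: the phosphate should stay hydrogen-bonded to O1–H through both bond formations, so that its 3,3'-aryl groups shield one face of C4 and the styrene aryl group takes the endo position, giving 2S. C4 follows from the endo approach as 2,4-cis (4S) and is erased in step 11, so both C4 epimers are usable provided they share 2S. Aryl ends at C2 because nucleophilic CH2 meets electrophilic C4 and the cation sits at the benzylic carbon. The step needs acetal ionisation to outrun acid-induced cyclisation of the ortho-prenyl phenol, cationic oligomerisation of 13 and loss of the acetal and silyl groups; the three ring oxygens of 11 should let 14 ionise with a weak acid at low temperature, and the full substitution of ring A excludes Friedel–Crafts self-condensation.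

Step 11
Reactants: 16 (2S,4S)-6-[2-(tert-butyldimethylsilyloxy)ethyl]-4-methoxy-2-[3-methoxy-4-(methoxymethoxy)phenyl]-5,7-bis(methoxymethoxy)-8-(3-methylbut-2-en-1-yl)chromane
Product: 18 (2S)-6-[2-(tert-butyldimethylsilyloxy)ethyl]-2-[3-methoxy-4-(methoxymethoxy)phenyl]-5,7-bis(methoxymethoxy)-8-(3-methylbut-2-en-1-yl)chroman-4-one, via C4 hemiketal 17 (not isolated)
Conditions: DDQ (1.3 equiv), CH2Cl2/pH 7 buffer (10:1), 0 °C to rt
Reagents that add atoms: water, O
Why: Oxidation of an electron-rich benzylic ether by hydride abstraction with DDQ, as in the cleavage of alkoxybenzyl ethers; the C4–H bond, benzylic to the trioxygenated ring A and α to oxygen, is the most hydridic, water adds to the oxocarbenium ion and hemiketal 17 loses methanol to the ketone. C2 is untouched, both C4 epimers converge, and no free phenol is present to cyclise oxidatively onto the prenyl group.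

Step 12
Reactants: 18 (2S)-6-[2-(tert-butyldimethylsilyloxy)ethyl]-2-[3-methoxy-4-(methoxymethoxy)phenyl]-5,7-bis(methoxymethoxy)-8-(3-methylbut-2-en-1-yl)chroman-4-one
Product: 19 laxiflorin, (2S)-5,7-dihydroxy-6-(2-hydroxyethyl)-2-(4-hydroxy-3-methoxyphenyl)-8-(3-methylbut-2-en-1-yl)chroman-4-one
Conditions: HCl (3 M), MeOH, rt to 40 °C
Reagents that add atoms: none
Why: Acid-catalysed acetal exchange with methanol should cleave the three methoxymethyl ethers and solvolyse the primary silyl ether in one operation; no base is used, so the retro-oxa-Michael opening that racemises 4'-hydroxyflavanones is avoided and C2 should stay S.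

## Compound list

1 | 2,4,6-trihydroxybenzaldehyde | O=Cc1c(O)cc(O)cc1O | starting material
2 | 4-(benzyloxy)-2,6-dihydroxybenzaldehyde | O=Cc1c(O)cc(OCc2ccccc2)cc1O | intermediate
3 | 4-(benzyloxy)-2,6-bis(methoxymethoxy)benzaldehyde | O=Cc1c(OCOC)cc(OCc2ccccc2)cc1OCOC | intermediate
4 | 5-(benzyloxy)-2-ethenyl-1,3-bis(methoxymethoxy)benzene | C=Cc1c(OCOC)cc(OCc2ccccc2)cc1OCOC | intermediate
5 | 9-{2-[4-(benzyloxy)-2,6-bis(methoxymethoxy)phenyl]ethyl}-9-borabicyclo[3.3.1]nonane (not isolated) | COCOc1cc(OCc2ccccc2)cc(OCOC)c1CCB1C2CCCC1CCC2 | intermediate
6 | 2-[4-(benzyloxy)-2,6-bis(methoxymethoxy)phenyl]ethan-1-ol | OCCc1c(OCOC)cc(OCc2ccccc2)cc1OCOC | intermediate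
7 | {2-[4-(benzyloxy)-2,6-bis(methoxymethoxy)phenyl]ethoxy}(tert-butyl)dimethylsilane | CC(C)(C)[Si](C)(C)OCCc1c(OCOC)cc(OCc2ccccc2)cc1OCOC | intermediate
8 | 4-[2-(tert-butyldimethylsilyloxy)ethyl]-3,5-bis(methoxymethoxy)phenol | CC(C)(C)[Si](C)(C)OCCc1c(OCOC)cc(O)cc1OCOC | intermediate
9 | prenyl bromide (1-bromo-3-methylbut-2-ene) | CC(C)=CCBr | starting material
10 | 4-[2-(tert-butyldimethylsilyloxy)ethyl]-3,5-bis(methoxymethoxy)-2-(3-methylbut-2-en-1-yl)phenol | CC(C)(C)[Si](C)(C)OCCc1c(OCOC)cc(O)c(CC=C(C)C)c1OCOC | intermediate
11 | 5-[2-(tert-butyldimethylsilyloxy)ethyl]-2-hydroxy-4,6-bis(methoxymethoxy)-3-(3-methylbut-2-en-1-yl)benzaldehyde | O=Cc1c(O)c(CC=C(C)C)c(OCOC)c(CCO[Si](C)(C)C(C)(C)C)c1OCOC | intermediate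
12 | 2-methoxy-4-vinylphenol | C=Cc1ccc(O)c(OC)c1 | starting material
13 | 4-ethenyl-2-methoxy-1-(methoxymethoxy)benzene | C=Cc1ccc(OCOC)c(OC)c1 | intermediate
14 | 4-[2-(tert-butyldimethylsilyloxy)ethyl]-2-(dimethoxymethyl)-3,5-bis(methoxymethoxy)-6-(3-methylbut-2-en-1-yl)phenol, the dimethyl acetal of 11 (not isolated) | COC(OC)c1c(O)c(CC=C(C)C)c(OCOC)c(CCO[Si](C)(C)C(C)(C)C)c1OCOC | intermediate
15 | 4-[2-(tert-butyldimethylsilyloxy)ethyl]-6-(methoxymethylidene)-3,5-bis(methoxymethoxy)-2-(3-methylbut-2-en-1-yl)cyclohexa-2,4-dien-1-one, the methoxy ortho-quinone methide (not isolated; reacts as its O-protonated ion pair with the catalyst) | COC=C1C(=O)C(CC=C(C)C)=C(OCOC)C(CCO[Si](C)(C)C(C)(C)C)=C1OCOC | intermediate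
16 | (2S,4S)-6-[2-(tert-butyldimethylsilyloxy)ethyl]-4-methoxy-2-[3-methoxy-4-(methoxymethoxy)phenyl]-5,7-bis(methoxymethoxy)-8-(3-methylbut-2-en-1-yl)chromane (2,4-cis) | COc1cc([C@@H]2C[C@H](OC)c3c(OCOC)c(CCO[Si](C)(C)C(C)(C)C)c(OCOC)c(CC=C(C)C)c3O2)ccc1OCOC | intermediate
17 | (2S)-6-[2-(tert-butyldimethylsilyloxy)ethyl]-4-methoxy-2-[3-methoxy-4-(methoxymethoxy)phenyl]-5,7-bis(methoxymethoxy)-8-(3-methylbut-2-en-1-yl)chroman-4-ol, C4 epimers (not isolated) | COc1cc([C@@H]2CC(O)(OC)c3c(OCOC)c(CCO[Si](C)(C)C(C)(C)C)c(OCOC)c(CC=C(C)C)c3O2)ccc1OCOC | intermediate
18 | (2S)-6-[2-(tert-butyldimethylsilyloxy)ethyl]-2-[3-methoxy-4-(methoxymethoxy)phenyl]-5,7-bis(methoxymethoxy)-8-(3-methylbut-2-en-1-yl)chroman-4-one | COc1cc([C@@H]2CC(=O)c3c(OCOC)c(CCO[Si](C)(C)C(C)(C)C)c(OCOC)c(CC=C(C)C)c3O2)ccc1OCOC | intermediate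
19 | laxiflorin, (2S)-5,7-dihydroxy-6-(2-hydroxyethyl)-2-(4-hydroxy-3-methoxyphenyl)-8-(3-methylbut-2-en-1-yl)chroman-4-one | COc1cc([C@@H]2CC(=O)c3c(O)c(CCO)c(O)c(CC=C(C)C)c3O2)ccc1O | target

## Step count and least certain steps

Total: 12 steps. Longest linear sequence: 11 steps (steps 1 to 8 and 10 to 12, from 1).

**Step 10 (key step, proposed new method).**
- What may go wrong: poor facial selectivity at C2, because the styrene offers no hydrogen-bond donor and the strongly stabilised oxocarbenium ion may react as a loose ion pair.
- An unselective endo/exo approach would give C2 epimers that become enantiomers after step 11.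
- Capture by the styrene may be slow, with cationic oligomerisation of 13 or acid-induced cyclisation of the prenyl group onto O1–H taking over.
- First variation within the step: a more confined acid of the same family.
- Fallback (known chemistry), setting out from 11 and 13: the two are combined with trimethyl orthoformate and an achiral acid such as diphenyl hydrogen phosphate, the known acid-promoted cycloaddition. This should give 16 as a racemate together with the (2R,4R)-enantiomer of 16 F1. Oxidation with DDQ as in step 11 should give 18 together with the (2R)-enantiomer of 18 F2. Preparative chromatography on a chiral stationary phase then returns the route at 18.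

**Step 11.**
- What may go wrong: hydride abstraction at the prenyl methylene (benzylic and allylic on the same electron-rich ring) or at C2, or ionisation of the C4 ether by the acidic reduced quinone followed by elimination to the 2H-chromene.
- Fallback, setting out from 16: mild aqueous acid (pyridinium p-toluenesulfonate, wet acetone) exchanges the C4 methoxy group for hydroxyl by solvolysis to give the flavan-4-ol F3 as C4 epimers. Oxidation of the alcohol with Dess–Martin periodinane returns the route at 18.

**Step 7.**
- What may go wrong: O-alkylation of the phenoxide and a second C-alkylation at the remaining ortho position.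
- Fallback, setting out from 8: O-alkylation catalysed by zerovalent palladium, Pd(PPh3)4, with tert-butyl 2-methylbut-3-en-2-yl carbonate gives the tertiary allyl aryl ether F4. Aromatic Claisen rearrangement in refluxing toluene moves the group to the ortho carbon with allylic inversion and returns the route at 10.

**Step 12.**
- What may go wrong: acid-induced cyclisation of the prenyl group onto the freed 7-OH, addition of methanol across the alkene, or partial loss of configuration by acid-induced opening at C2.
- Fallback, setting out from 18: HF·pyridine in THF removes the silyl ether to give the tris(methoxymethyl) alcohol F5. ZnBr2 with propane-1-thiol in CH2Cl2 at 0 °C then cleaves the three acetals under aprotic conditions within minutes and returns the route at 19.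

**Step 1.**
- What may go wrong: alkylation of a second hydroxyl and C-benzylation of the phloroglucinol ring.
- Fallback, setting out from 1: Mitsunobu etherification with benzyl alcohol (PPh3, diisopropyl azodicarboxylate) selects the most acidic hydroxyl through the alkoxyphosphonium ion without a free phenoxide and returns the route at 2. It makes no new compound (F0).

## Further compounds

F1 | step 10 | (2R,4R)-enantiomer of 16, second component of the racemic adduct | COc1cc([C@H]2C[C@@H](OC)c3c(OCOC)c(CCO[Si](C)(C)C(C)(C)C)c(OCOC)c(CC=C(C)C)c3O2)ccc1OCOC
F2 | step 10 | (2R)-enantiomer of 18, removed on the chiral phase | COc1cc([C@H]2CC(=O)c3c(OCOC)c(CCO[Si](C)(C)C(C)(C)C)c(OCOC)c(CC=C(C)C)c3O2)ccc1OCOC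
F3 | step 11 | (2S)-6-[2-(tert-butyldimethylsilyloxy)ethyl]-2-[3-methoxy-4-(methoxymethoxy)phenyl]-5,7-bis(methoxymethoxy)-8-(3-methylbut-2-en-1-yl)chroman-4-ol, C4 epimers | COc1cc([C@@H]2CC(O)c3c(OCOC)c(CCO[Si](C)(C)C(C)(C)C)c(OCOC)c(CC=C(C)C)c3O2)ccc1OCOC
F4 | step 7 | tert-butyl{2-[2,6-bis(methoxymethoxy)-4-(2-methylbut-3-en-2-yloxy)phenyl]ethoxy}dimethylsilane | CC(C)(C)[Si](C)(C)OCCc1c(OCOC)cc(OC(C)(C)C=C)cc1OCOC
F5 | step 12 | (2S)-6-(2-hydroxyethyl)-2-[3-methoxy-4-(methoxymethoxy)phenyl]-5,7-bis(methoxymethoxy)-8-(3-methylbut-2-en-1-yl)chroman-4-one | COc1cc([C@@H]2CC(=O)c3c(OCOC)c(CCO)c(OCOC)c(CC=C(C)C)c3O2)ccc1OCOC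
F0 | step 1 | none | none
A1 | alternative 1 | (2S)-2-[3-methoxy-4-(methoxymethoxy)phenyl]-6-[5-methyl-1-oxo-1-(2-oxooxolan-3-yl)hex-4-en-2-yl]-2,3-dihydro-4H-pyran-4-one, side-chain stereocentres unspecified | COCOc1ccc([C@@H]2CC(=O)C=C(C(CC=C(C)C)C(=O)C3CCOC3=O)O2)cc1OC
A2 | alternative 1 | 4'-O-methoxymethyl laxiflorin | COCOc1ccc([C@@H]2CC(=O)c3c(O)c(CCO)c(O)c(CC=C(C)C)c3O2)cc1OC
A3 | alternative 2 | 2-diazo-1-{2-[4-(tert-butyldimethylsilyloxy)-3-methoxybenzyloxy]-4,6-bis(tert-butyldimethylsilyloxy)-5-[2-(tert-butyldimethylsilyloxy)ethyl]-3-(3-methylbut-2-en-1-yl)phenyl}ethan-1-one | [N-]=[N+]=CC(=O)c1c(O[Si](C)(C)C(C)(C)C)c(CCO[Si](C)(C)C(C)(C)C)c(O[Si](C)(C)C(C)(C)C)c(CC=C(C)C)c1OCc1ccc(O[Si](C)(C)C(C)(C)C)c(OC)c1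
A4 | alternative 2 | (S)-tetrakis(tert-butyldimethylsilyl) laxiflorin | CC(C)(C)[Si](C)(C)Oc1ccc([C@@H]2CC(=O)c3c(O[Si](C)(C)C(C)(C)C)c(CCO[Si](C)(C)C(C)(C)C)c(O[Si](C)(C)C(C)(C)C)c(CC=C(C)C)c3O2)cc1OC
A5 | alternative 3 | 2-(trimethylsilyloxy)-3-[5-methyl-1-(trimethylsilyloxy)hexa-1,4-dien-1-yl]-4,5-dihydrofuran, enol ether geometry unspecified | C[Si](C)(C)OC1=C(C(O[Si](C)(C)C)=CCC=C(C)C)CCO1
A6 | alternative 3 | (S)-5-bromo-2-[4-(tert-butyldimethylsilyloxy)-3-methoxyphenyl]-2,3-dihydro-4H-pyran-4-one | CC(C)(C)[Si](C)(C)Oc1ccc([C@@H]2CC(=O)C(Br)=CO2)cc1OC
A7 | alternative 3 | 4'-O-(tert-butyldimethylsilyl) laxiflorin | CC(C)(C)[Si](C)(C)Oc1ccc([C@@H]2CC(=O)c3c(O)c(CCO)c(O)c(CC=C(C)C)c3O2)cc1OC
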